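# Epigallocatechin 7-O-gallate by epoxide–arene closure of ring C

## Analysis of the target

The target is a flavan: a 3,4-dihydro-2H-chromene in which ring A (C4a to C8a, oxygenated at C5 and C7) is fused to the pyran ring C (O1, C2, C3, C4). C2 carries the 3,4,5-trihydroxyphenyl ring B, C3 a free hydroxyl, and O7 a 3,4,5-trihydroxybenzoyl (galloyl) ester. There are two stereocentres, C2 and C3, both R, with the aryl group and the hydroxyl cis on ring C (the epi series). The molecule has eight free phenols, two of them in air-sensitive pyrogallol units, and a phenyl-type ester at O7 that base or nucleophiles cleave. Its benzylic C2–O1 bond ionises under acid and lets C2 epimerise under base. The main difficulty is that O7 alone must be acylated while O5, its near-twin on a ring that starts as symmetric phloroglucinol, and O3 stay free. O5 and O7 therefore have to be told apart before or during ring construction, and the last deprotection has to be neutral. The strategy rests on C4, a bare methylene that links the carbinol carbon C3 to C4a, a ring A carbon ortho to the O1-bearing C8a and para to the O7-bearing C7. A C3–C4 oxirane hung from ring A through the O1–C2 ether therefore holds its terminal carbon next to C4a, and its opening by the arene forms C4–C4a, ring C and the C3 hydroxyl in one event. That event touches neither stereocentre, so both can be fixed beforehand in an acyclic epoxy alcohol.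

## Retrosynthetic reasoning

**14 from 13.** The seven benzylic C–O bonds are cut last: six benzyl ethers on ring B and on the galloyl unit, and the benzyl carbonate on O5. One neutral hydrogenolysis then frees all phenols at once, and the ester, the C2–O1 bond and the cis stereochemistry never meet acid or base.

**13 from 10 and 12.** The ester bond between O7 and the galloyl carbonyl is cut next. In 10 the O7 hydroxyl is the only free phenol, so the forward acylation only has to prefer a phenol over the hindered secondary C3 hydroxyl. The acid chloride 12 comes from the acid 11.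

**10 from 9.** The O7–Si bond is cut. A silyl ether at O7 is the one group in 9 that can be removed without hydrogen and without touching benzyl ethers, so it marks the oxygen that will carry the ester. The forward cleavage must spare the aryl carbonate on O5.

**9 from 8.** The C4–C4a bond is cut, which opens ring C and returns the C3 hydroxyl to an oxirane. This is the disconnection that the C4 methylene invites. It removes one ring and one skeletal bond and leaves an aryl ether in which both stereocentres already exist. The forward reaction is an intramolecular Friedel–Crafts alkylation. It has to choose the terminal oxirane carbon (six-membered ring) and, of the two ring A carbons ortho to O1, the one para to the silyloxy group. That second choice decides that silicon ends on O7 and the carbonate on O5.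

**8 from 6 and 7.** The carbonate C–O5 bond is cut. The carbonate makes O5 a weak donor during the ring closure and leaves in the final hydrogenolysis. It is put on after the ether is made, when 6 has a single free phenol.

**6 from 3 and 5.** The C2–O1 ether bond is cut at the benzylic carbon. The forward reaction is a Mitsunobu etherification that inverts the carbinol, so the erythro epoxy alcohol 3 gives the threo ether needed for a 2,3-cis flavan. The diol 5 is used in excess so that only one of its two equivalent hydroxyls reacts.

**5 from 4; 3 from 2; 2 from 1.** Monosilylation of the symmetric triol 4 gives 5. The oxirane oxygen of 3 is removed to the racemic allylic alcohol 2. A titanium–tartrate kinetic resolution in the forward direction sets the oxirane carbon (future C3) and selects the carbinol enantiomer in one step. Cutting the bond between the carbinol carbon and the vinyl group leads to the aldehyde 1.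

## Alternatives that were turned down

**Alternative 1: aryne, formamide and ketone three-component assembly.** This cuts O1–C8a, C4–C4a, C3–C4 and O1–C2 together. Fluoride releases an aryne from the silyl triflate A1, N,N-dimethylformamide A2 adds across it (its oxygen becomes O1 and its formyl carbon C4), the enolate of ketone A3 adds at C4, dimethylamine is lost, and the phenoxide closes onto the ketone carbon to give the chromen-2-ol A4.
- For it: it is the most convergent of the four routes. It is stronger than the chosen route in bond count, since ring C is built from three pieces in one flask. O5 and O7 are differentiated from the start, and the 3-alkoxy group of the aryne steers the addition reliably.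
- Against it: A4 is a racemic hemiketal at the flavene oxidation level, so neither stereocentre of the target exists yet. C2 must exchange OH for H and the C3–C4 enol ether must be reduced, cis and in one enantiomeric series, and no dependable asymmetric reduction of such a tetrasubstituted enol ether or flavylium ion is at hand. A1 itself needs several steps. The methoxymethyl groups come off only with acid, which the electron-rich flavan tolerates poorly, and their removal frees O3 and O7 together.
- Comparison: the chosen route forms only one bond in its key step, but it arrives there with both stereocentres fixed by two well-understood operations and needs three steps afterwards.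

**Alternative 2: ortho-quinone methide cycloaddition with a Z-enol ester.** This cuts C3–C4 and O1–C2. Acid releases the ortho-quinone methide from the hydroxybenzyl alcohol A5, and a chiral BINOL-derived phosphoric acid guides its [4+2] addition to the (Z)-enol benzoate A6, giving the cis-flavan-3-yl benzoate A7.
- For it: ring C and both stereocentres arise in one step, with cis following from the Z geometry. On this point it is clearly stronger than the chosen key step, which creates no stereocentre.
- Against it: the quinone methide is unsubstituted at the methide carbon (the future C4 methylene). Such species are short-lived and oligomerise, and enantiocontrol by a phosphate is far less secure for them than for aryl-substituted ones. The alkene of A6 carries two competing donors. Only if the aryl group outweighs the acyloxy group does O1 bond to C2, and otherwise the 2-acyloxy-3-aryl chroman forms. A6 must be made and kept as the pure Z isomer under acid, and A5 needs a regiocontrolled hydroxymethylation of a differentiated phloroglucinol. The benzoate on O3 must be removed before O7 is acylated, because it could not be cleaved later beside the more labile aryl gallate. The same phenol-versus-alcohol selection as in the chosen route therefore returns.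
- Comparison: step counts are similar. The chosen route splits the stereochemical problem into a tartrate-controlled epoxidation and an SN2 inversion, each predictable from mechanism, and keeps the uncertainty to a regiochemical question.

**Alternative 3: copper-mediated aryl ether closure at C8a.** This cuts O1–C8a. The free benzylic hydroxyl of the syn bromo alcohol A8 is coupled with the ring A bromide (CuI, 1,10-phenanthroline, Cs2CO3) to give the cis-flavan A9, with retention because no bond at C2 is broken.
- For it: there is no cationic chemistry at C2. The ring A position is fixed by the bromide, so there is no site-selectivity question, which makes it stronger than the chosen route on that point. O3 is already a benzyl ether, so the later O7 acylation has no competitor, a second point in its favour.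
- Against it: A8 is far from simple materials. The C4–C4a bond has to be made separately on a ring A piece that carries bromine, benzyloxy and silyloxy groups in defined positions. The syn diol has to be installed and its two hydroxyls distinguished. The coupling joins a hindered secondary benzylic alkoxide to an electron-rich, doubly ortho-substituted aryl bromide, the least reactive combination for this chemistry, at high temperature with carbonate base. Under those conditions the aryl silyl ether can be lost and the benzylic alcohol oxidised or eliminated.
- Comparison: the chosen route accepts a regiochemical risk in ring A and a chemoselective acylation, and in return reaches its precursor in five steps from commercial materials and closes ring C at low temperature.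

Key step: step 6

Assumption: the titanium–tartrate epoxidation is taken to follow its usual face-selection rule for secondary allylic alcohols, so that with L-(+)-diisopropyl tartrate the (R)-enantiomer of 2 reacts fast and gives the erythro product; if the opposite sense were found, D-(−)-diisopropyl tartrate would be used and nothing else would change.

## Route

Step 1
Reactants: 1 3,4,5-tris(benzyloxy)benzaldehyde
Product: 2 rac-1-[3,4,5-tris(benzyloxy)phenyl]prop-2-en-1-ol
Conditions: CH2=CHMgBr (1.2 equiv), THF, −78 to 0 °C; aq. NH4Cl
Reagents that add atoms: vinylmagnesium bromide, C=C[Mg]Br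
Why: 1,2-addition of a Grignard reagent to a non-enolisable aryl aldehyde; the alcohol is racemic and its configuration is sorted out in step 2.

Step 2
Reactants: 2 rac-1-[3,4,5-tris(benzyloxy)phenyl]prop-2-en-1-ol
Product: 3 (S)-[(2R)-oxiran-2-yl][3,4,5-tris(benzyloxy)phenyl]methanol (erythro)
Conditions: Ti(OiPr)4 (0.2 equiv), L-(+)-diisopropyl tartrate (0.24 equiv), t-BuOOH (0.45 equiv), 4 Å MS, CH2Cl2, −20 °C; citric acid work-up
Reagents that add atoms: tert-butyl hydroperoxide, CC(C)(C)OO
Why: Sharpless kinetic resolution: the titanium–tartrate complex should epoxidise the (R)-alcohol much faster than its antipode and on the face that gives the erythro epoxy alcohol, so the tartrate fixes the oxirane carbon (future C3) and selects the carbinol configuration that step 4 inverts into C2. The oxidant is kept below half an equivalent so that the slow (S)-enantiomer of 2 stays behind and is separated; at most half of 2 can be converted.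

Step 3
Reactants: 4 phloroglucinol (benzene-1,3,5-triol)
Product: 5 5-[(triisopropylsilyl)oxy]benzene-1,3-diol
Conditions: i-Pr3SiCl (0.5 equiv relative to 4), imidazole, DMF, 0 °C to rt
Reagents that add atoms: chlorotriisopropylsilane, CC(C)[Si](Cl)(C(C)C)C(C)C
Why: Silylation of a phenol with a silyl chloride and imidazole; the three hydroxyls are equivalent, the triol is used in excess so that the mono-ether should predominate, and unreacted 4 is removed by aqueous extraction.

Step 4
Reactants: 3 (S)-[(2R)-oxiran-2-yl][3,4,5-tris(benzyloxy)phenyl]methanol; 5 5-[(triisopropylsilyl)oxy]benzene-1,3-diol (3 equiv)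
Product: 6 3-{(R)-[(2R)-oxiran-2-yl][3,4,5-tris(benzyloxy)phenyl]methoxy}-5-[(triisopropylsilyl)oxy]phenol (threo)
Conditions: PPh3, DIAD, toluene/THF, 0 °C to rt
Reagents that add atoms: none
Why: Mitsunobu etherification: the phenoxide displaces the oxyphosphonium group by SN2, which inverts the benzylic carbinol to R and turns the erythro alcohol into the threo ether. The oxirane is inert under these neutral conditions, and the excess of the diol keeps its second hydroxyl from reacting.

Step 5
Reactants: 6 3-{(R)-[(2R)-oxiran-2-yl][3,4,5-tris(benzyloxy)phenyl]methoxy}-5-[(triisopropylsilyl)oxy]phenol; 7 benzyl chloroformate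
Product: 8 benzyl 3-{(R)-[(2R)-oxiran-2-yl][3,4,5-tris(benzyloxy)phenyl]methoxy}-5-[(triisopropylsilyl)oxy]phenyl carbonate
Conditions: pyridine, CH2Cl2, 0 °C
Reagents that add atoms: none
Why: Acylation of the only remaining phenol by a chloroformate with pyridine; the oxirane and the aryl silyl ether do not react under these conditions.

Step 6
Reactants: 8 benzyl 3-{(R)-[(2R)-oxiran-2-yl][3,4,5-tris(benzyloxy)phenyl]methoxy}-5-[(triisopropylsilyl)oxy]phenyl carbonate
Product: 9 benzyl (2R,3R)-3-hydroxy-7-[(triisopropylsilyl)oxy]-2-[3,4,5-tris(benzyloxy)phenyl]-3,4-dihydro-2H-chromen-5-yl carbonate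
Conditions: BF3·OEt2 (0.3 equiv), CH2Cl2 (0.01 M), −78 to −40 °C; Et3N, then aq. NaHCO3
Reagents that add atoms: none
Why: BF3 binds the oxirane oxygen, and the ring A carbon ortho to O1 and para to the silyloxy group (the future C4a) attacks the unsubstituted oxirane carbon from the rear; loss of a proton from the arenium ion restores the arene and leaves the C3 oxygen as a boron alkoxide that is protonated on work-up. The closest known reaction type is the Lewis acid-mediated intramolecular Friedel–Crafts (epoxide–arene) cyclisation of aryl glycidyl ethers to chroman-3-ols. Ring C closes in the 6-endo mode of epoxide opening; the 5-exo mode to a dihydrobenzofuran would require attack at the secondary oxirane carbon, which is more hindered, inductively deactivated by the neighbouring C2–O1 bond and poorly aligned for a five-membered transition state. No stereocentre is formed: the bonds C2–O1, C2–C3 and C3–O stay intact, so the threo ether should emerge as the 2,3-cis flavan with both centres R. The step needs site selectivity between the two ring A carbons ortho to O1: the one that becomes C4a has the strong silyloxy donor in the para position, whereas the other (C8 of the product) has only the weakly donating carbonate para to it and is flanked by the bulky triisopropylsilyloxy group. It also needs the oxirane to react in preference to the benzylic C2–O1 ether, which low temperature, a substoichiometric amount of Lewis acid and the cation-destabilising oxygen on the adjacent carbon should ensure. High dilution suppresses intermolecular alkylation.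

Step 7
Reactants: 9 benzyl (2R,3R)-3-hydroxy-7-[(triisopropylsilyl)oxy]-2-[3,4,5-tris(benzyloxy)phenyl]-3,4-dihydro-2H-chromen-5-yl carbonate
Product: 10 benzyl (2R,3R)-3,7-dihydroxy-2-[3,4,5-tris(benzyloxy)phenyl]-3,4-dihydro-2H-chromen-5-yl carbonate
Conditions: TBAF (1.1 equiv), AcOH (1.2 equiv), THF, 0 °C
Reagents that add atoms: none
Why: Fluoride attacks silicon and releases the O7 phenol; aryl silyl ethers cleave readily because phenoxide is a good leaving group. Acetic acid buffers the fluoride and protonates the phenoxide at once, which should protect the aryl carbonate on O5 from cleavage or transfer.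

Step 8
Reactants: 11 3,4,5-tris(benzyloxy)benzoic acid
Product: 12 3,4,5-tris(benzyloxy)benzoyl chloride
Conditions: (COCl)2, cat. DMF, CH2Cl2, 0 °C to rt; evaporation, used crude
Reagents that add atoms: oxalyl chloride, O=C(Cl)C(=O)Cl
Why: Conversion of a carboxylic acid into its chloride through the chloroiminium species formed from oxalyl chloride and catalytic DMF; benzyl ethers are not affected.

Step 9
Reactants: 10 benzyl (2R,3R)-3,7-dihydroxy-2-[3,4,5-tris(benzyloxy)phenyl]-3,4-dihydro-2H-chromen-5-yl carbonate; 12 3,4,5-tris(benzyloxy)benzoyl chloride
Product: 13 (2R,3R)-5-{[(benzyloxy)carbonyl]oxy}-3-hydroxy-2-[3,4,5-tris(benzyloxy)phenyl]-3,4-dihydro-2H-chromen-7-yl 3,4,5-tris(benzyloxy)benzoate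
Conditions: 12 (1.05 equiv), i-Pr2NEt (1.5 equiv), CH2Cl2, −20 to 0 °C, no acyl-transfer catalyst
Reagents that add atoms: none
Why: Base-mediated O-acylation of a phenol by an acid chloride: the hydrogen-bonded ammonium phenoxide at O7 is much more nucleophilic than the hindered secondary C3 hydroxyl, which needs a nucleophilic catalyst to react at this temperature. The carbonate blocks O5, the only other phenol oxygen.

Step 10
Reactants: 13 (2R,3R)-5-{[(benzyloxy)carbonyl]oxy}-3-hydroxy-2-[3,4,5-tris(benzyloxy)phenyl]-3,4-dihydro-2H-chromen-7-yl 3,4,5-tris(benzyloxy)benzoate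
Product: 14 epigallocatechin 7-O-gallate, (2R,3R)-3,5-dihydroxy-2-(3,4,5-trihydroxyphenyl)-3,4-dihydro-2H-chromen-7-yl 3,4,5-trihydroxybenzoate
Conditions: H2 (1 atm), Pd(OH)2/C, THF/EtOAc, rt; filtration and concentration under argon
Reagents that add atoms: none
Why: Heterogeneous hydrogenolysis should cleave the six benzyl ethers and the benzyl carbonate, which loses carbon dioxide, under neutral conditions. The aryl ester, the C2–O1 bond and both stereocentres are expected to survive at low pressure in a solvent mixture without alcohol.

## Compound list

1 | 3,4,5-tris(benzyloxy)benzaldehyde | O=Cc1cc(OCc2ccccc2)c(OCc2ccccc2)c(OCc2ccccc2)c1 | starting material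
2 | rac-1-[3,4,5-tris(benzyloxy)phenyl]prop-2-en-1-ol | OC(C=C)c1cc(OCc2ccccc2)c(OCc2ccccc2)c(OCc2ccccc2)c1 | intermediate
3 | (S)-[(2R)-oxiran-2-yl][3,4,5-tris(benzyloxy)phenyl]methanol | O[C@@H](c1cc(OCc2ccccc2)c(OCc2ccccc2)c(OCc2ccccc2)c1)[C@H]1CO1 | intermediate
4 | phloroglucinol | Oc1cc(O)cc(O)c1 | starting material
5 | 5-[(triisopropylsilyl)oxy]benzene-1,3-diol | CC(C)[Si](C(C)C)(C(C)C)Oc1cc(O)cc(O)c1 | intermediate
6 | 3-{(R)-[(2R)-oxiran-2-yl][3,4,5-tris(benzyloxy)phenyl]methoxy}-5-[(triisopropylsilyl)oxy]phenol | Oc1cc(O[Si](C(C)C)(C(C)C)C(C)C)cc(O[C@H](c2cc(OCc3ccccc3)c(OCc3ccccc3)c(OCc3ccccc3)c2)[C@H]2CO2)c1 | intermediate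
7 | benzyl chloroformate | O=C(Cl)OCc1ccccc1 | starting material
8 | benzyl 3-{(R)-[(2R)-oxiran-2-yl][3,4,5-tris(benzyloxy)phenyl]methoxy}-5-[(triisopropylsilyl)oxy]phenyl carbonate | O=C(OCc1ccccc1)Oc1cc(O[Si](C(C)C)(C(C)C)C(C)C)cc(O[C@H](c2cc(OCc3ccccc3)c(OCc3ccccc3)c(OCc3ccccc3)c2)[C@H]2CO2)c1 | intermediate
9 | benzyl (2R,3R)-3-hydroxy-7-[(triisopropylsilyl)oxy]-2-[3,4,5-tris(benzyloxy)phenyl]-3,4-dihydro-2H-chromen-5-yl carbonate | CC(C)[Si](C(C)C)(C(C)C)Oc1cc(OC(=O)OCc3ccccc3)c2c(c1)O[C@H](c1cc(OCc3ccccc3)c(OCc3ccccc3)c(OCc3ccccc3)c1)[C@H](O)C2 | intermediate
10 | benzyl (2R,3R)-3,7-dihydroxy-2-[3,4,5-tris(benzyloxy)phenyl]-3,4-dihydro-2H-chromen-5-yl carbonate | Oc1cc(OC(=O)OCc3ccccc3)c2c(c1)O[C@H](c1cc(OCc3ccccc3)c(OCc3ccccc3)c(OCc3ccccc3)c1)[C@H](O)C2 | intermediate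
11 | 3,4,5-tris(benzyloxy)benzoic acid | O=C(O)c1cc(OCc2ccccc2)c(OCc2ccccc2)c(OCc2ccccc2)c1 | starting material
12 | 3,4,5-tris(benzyloxy)benzoyl chloride | O=C(Cl)c1cc(OCc2ccccc2)c(OCc2ccccc2)c(OCc2ccccc2)c1 | intermediate
13 | (2R,3R)-5-{[(benzyloxy)carbonyl]oxy}-3-hydroxy-2-[3,4,5-tris(benzyloxy)phenyl]-3,4-dihydro-2H-chromen-7-yl 3,4,5-tris(benzyloxy)benzoate | O=C(Oc1cc(OC(=O)OCc3ccccc3)c2c(c1)O[C@H](c1cc(OCc3ccccc3)c(OCc3ccccc3)c(OCc3ccccc3)c1)[C@H](O)C2)c1cc(OCc2ccccc2)c(OCc2ccccc2)c(OCc2ccccc2)c1 | intermediate
14 | epigallocatechin 7-O-gallate | O=C(Oc1cc(O)c2c(c1)O[C@H](c1cc(O)c(O)c(O)c1)[C@H](O)C2)c1cc(O)c(O)c(O)c1 | target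

## Step count and least certain steps

Total: 10 steps. Longest linear sequence: 8 steps (steps 1, 2, 4, 5, 6, 7, 9 and 10, from 1 to 14).

**Step 6 (key step).** The most likely failure is ring closure through the other carbon ortho to O1, the one between O1 and the silyloxy group, because the electronic preference for the carbon para to the silyloxy group over the carbon para to the carbonate is moderate. A second failure is Lewis-acid ionisation of the benzylic C2–O1 bond, or participation of ring B at the secondary oxirane carbon, with loss of configuration at C2 or skeletal rearrangement. The fallback sets out from 6, before the carbonate is put on. Its free hydroxyl (the future O5) is converted into the magnesium phenoxide with Bu2Mg in toluene. Magnesium on O5 can bind the oxirane oxygen and deliver the terminal carbon to the ortho carbon C4a through a six-membered chelate (ortho-specific C-alkylation of a metal phenoxide by a coordinated epoxide). No free Lewis acid is present, and the site is fixed by the template and not by a balance of donors. This should give (2R,3R)-7-[(triisopropylsilyl)oxy]-2-[3,4,5-tris(benzyloxy)phenyl]-3,4-dihydro-2H-chromene-3,5-diol F1. Carbonate formation at the phenol of F1 with 7 (i-Pr2NEt, CH2Cl2, −20 °C) comes back to the route at 9.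

**Step 4.** Partial ionisation of the activated benzylic oxyphosphonium ion would erode the inversion and lead to the erythro ether and, later, the 2,3-trans flavan. The second free hydroxyl of 5 can also be etherified, or the very electron-rich ring alkylated at carbon. The fallback changes the nucleophile and the order of assembly. 5 is first converted with 7 (0.9 equiv, pyridine, CH2Cl2, −20 °C) into benzyl 3-hydroxy-5-[(triisopropylsilyl)oxy]phenyl carbonate F2. F2 has one hydroxyl, a less nucleophilic ring and a more acidic phenol that forms the ion pair faster. Etherification of 3 with F2 (PPh3, DIAD, toluene) gives the precursor directly, so the fallback sets out from 5 and 3 and comes back to the route at 8, bypassing 6.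

**Step 9.** Competing acylation of the C3 hydroxyl, or transfer of the O5 carbonate by the O7 phenoxide, would give mixtures of esters. The fallback sets out from 9 and masks O3 with a group that the final hydrogenolysis removes anyway. Treatment of 9 with 7 (pyridine, DMAP) gives benzyl (2R,3R)-5-{[(benzyloxy)carbonyl]oxy}-7-[(triisopropylsilyl)oxy]-2-[3,4,5-tris(benzyloxy)phenyl]-3,4-dihydro-2H-chromen-3-yl carbonate F5. Buffered fluoride then gives benzyl (2R,3R)-5-{[(benzyloxy)carbonyl]oxy}-7-hydroxy-2-[3,4,5-tris(benzyloxy)phenyl]-3,4-dihydro-2H-chromen-3-yl carbonate F6. F6 has a single free hydroxyl, and acylation with 12 gives (2R,3R)-3,5-bis{[(benzyloxy)carbonyl]oxy}-2-[3,4,5-tris(benzyloxy)phenyl]-3,4-dihydro-2H-chromen-7-yl 3,4,5-tris(benzyloxy)benzoate F7. Hydrogenolysis of F7 over Pd(OH)2/C comes back to the route at 14.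

**Step 7.** Fluoride or the liberated phenoxide may cleave or redistribute the aryl carbonate on O5 before the phenoxide is protonated. The fallback never lets the free phenoxide accumulate. The chloride 12 is converted with KF (cat. 18-crown-6, MeCN) into 3,4,5-tris(benzyloxy)benzoyl fluoride F8. 9 is then treated with F8 and a catalytic amount of tetrabutylammonium difluorotriphenylsilicate in THF. Each phenoxide released from silicon is acylated at once, and the fluoride set free carries the chain (fluoride-catalysed exchange of a silyl ether for an ester). The fallback sets out from 9 and 12 and comes back to the route at 13, bypassing 10.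

**Step 2.** Terminal vinyl carbinols are epoxidised slowly, so insufficient rate discrimination between the enantiomers, or titanium-promoted opening of the sensitive benzylic epoxy alcohol during a long reaction, would lower the enantiomeric purity of 3. The fallback sets out from 2 and separates the two selection events. Immobilised Candida antarctica lipase B with vinyl acetate should acylate the (R)-enantiomer (Kazlauskas rule) to give (R)-1-[3,4,5-tris(benzyloxy)phenyl]prop-2-en-1-yl acetate F3, which is separated from the unreacted alcohol. Methanolysis (K2CO3, MeOH) gives (R)-1-[3,4,5-tris(benzyloxy)phenyl]prop-2-en-1-ol F4. Epoxidation of F4 with the same titanium and L-(+)-tartrate system and a full equivalent of t-BuOOH is then a matched, reagent-controlled reaction that leaves any residual antipode behind, and it comes back to the route at 3.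

## Further compounds

F1 | step 6 | (2R,3R)-7-[(triisopropylsilyl)oxy]-2-[3,4,5-tris(benzyloxy)phenyl]-3,4-dihydro-2H-chromene-3,5-diol | CC(C)[Si](C(C)C)(C(C)C)Oc1cc(O)c2c(c1)O[C@H](c1cc(OCc3ccccc3)c(OCc3ccccc3)c(OCc3ccccc3)c1)[C@H](O)C2
F2 | step 4 | benzyl 3-hydroxy-5-[(triisopropylsilyl)oxy]phenyl carbonate | O=C(OCc1ccccc1)Oc1cc(O)cc(O[Si](C(C)C)(C(C)C)C(C)C)c1
F3 | step 2 | (R)-1-[3,4,5-tris(benzyloxy)phenyl]prop-2-en-1-yl acetate | CC(=O)O[C@H](C=C)c1cc(OCc2ccccc2)c(OCc2ccccc2)c(OCc2ccccc2)c1
F4 | step 2 | (R)-1-[3,4,5-tris(benzyloxy)phenyl]prop-2-en-1-ol | O[C@H](C=C)c1cc(OCc2ccccc2)c(OCc2ccccc2)c(OCc2ccccc2)c1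
F5 | step 9 | benzyl (2R,3R)-5-{[(benzyloxy)carbonyl]oxy}-7-[(triisopropylsilyl)oxy]-2-[3,4,5-tris(benzyloxy)phenyl]-3,4-dihydro-2H-chromen-3-yl carbonate | CC(C)[Si](C(C)C)(C(C)C)Oc1cc(OC(=O)OCc3ccccc3)c2c(c1)O[C@H](c1cc(OCc3ccccc3)c(OCc3ccccc3)c(OCc3ccccc3)c1)[C@H](OC(=O)OCc1ccccc1)C2
F6 | step 9 | benzyl (2R,3R)-5-{[(benzyloxy)carbonyl]oxy}-7-hydroxy-2-[3,4,5-tris(benzyloxy)phenyl]-3,4-dihydro-2H-chromen-3-yl carbonate | Oc1cc(OC(=O)OCc3ccccc3)c2c(c1)O[C@H](c1cc(OCc3ccccc3)c(OCc3ccccc3)c(OCc3ccccc3)c1)[C@H](OC(=O)OCc1ccccc1)C2
F7 | step 9 | (2R,3R)-3,5-bis{[(benzyloxy)carbonyl]oxy}-2-[3,4,5-tris(benzyloxy)phenyl]-3,4-dihydro-2H-chromen-7-yl 3,4,5-tris(benzyloxy)benzoate | O=C(Oc1cc(OC(=O)OCc3ccccc3)c2c(c1)O[C@H](c1cc(OCc3ccccc3)c(OCc3ccccc3)c(OCc3ccccc3)c1)[C@H](OC(=O)OCc1ccccc1)C2)c1cc(OCc2ccccc2)c(OCc2ccccc2)c(OCc2ccccc2)c1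
F8 | step 7 | 3,4,5-tris(benzyloxy)benzoyl fluoride | O=C(F)c1cc(OCc2ccccc2)c(OCc2ccccc2)c(OCc2ccccc2)c1
A1 | alternative 1 | 3-(benzyloxy)-5-(methoxymethoxy)-2-(trimethylsilyl)phenyl trifluoromethanesulfonate | COCOc1cc(OCc2ccccc2)c([Si](C)(C)C)c(OS(=O)(=O)C(F)(F)F)c1
A2 | alternative 1 | N,N-dimethylformamide | CN(C)C=O
A3 | alternative 1 | 2-(methoxymethoxy)-1-[3,4,5-tris(benzyloxy)phenyl]ethan-1-one | COCOCC(=O)c1cc(OCc2ccccc2)c(OCc2ccccc2)c(OCc2ccccc2)c1
A4 | alternative 1 | 5-(benzyloxy)-3,7-bis(methoxymethoxy)-2-[3,4,5-tris(benzyloxy)phenyl]-2H-chromen-2-ol (racemic) | COCOc1cc(OCc3ccccc3)c2C=C(OCOC)C(O)(c3cc(OCc4ccccc4)c(OCc4ccccc4)c(OCc4ccccc4)c3)Oc2c1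
A5 | alternative 2 | 3-(benzyloxy)-2-(hydroxymethyl)-5-[(triisopropylsilyl)oxy]phenol | OCc1c(O)cc(O[Si](C(C)C)(C(C)C)C(C)C)cc1OCc1ccccc1
A6 | alternative 2 | (Z)-2-[3,4,5-tris(benzyloxy)phenyl]ethenyl benzoate | O=C(O/C=C\c1cc(OCc2ccccc2)c(OCc2ccccc2)c(OCc2ccccc2)c1)c1ccccc1
A7 | alternative 2 | (2R,3R)-5-(benzyloxy)-7-[(triisopropylsilyl)oxy]-2-[3,4,5-tris(benzyloxy)phenyl]-3,4-dihydro-2H-chromen-3-yl benzoate | CC(C)[Si](C(C)C)(C(C)C)Oc1cc(OCc3ccccc3)c2c(c1)O[C@H](c1cc(OCc3ccccc3)c(OCc3ccccc3)c(OCc3ccccc3)c1)[C@H](OC(=O)c1ccccc1)C2
A8 | alternative 3 | (1R,2R)-2-(benzyloxy)-3-{2-(benzyloxy)-6-bromo-4-[(triisopropylsilyl)oxy]phenyl}-1-[3,4,5-tris(benzyloxy)phenyl]propan-1-ol | O[C@H](c1cc(OCc2ccccc2)c(OCc2ccccc2)c(OCc2ccccc2)c1)[C@H](OCc1ccccc1)Cc1c(Br)cc(O[Si](C(C)C)(C(C)C)C(C)C)cc1OCc1ccccc1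
A9 | alternative 3 | (2R,3R)-3,5-bis(benzyloxy)-7-[(triisopropylsilyl)oxy]-2-[3,4,5-tris(benzyloxy)phenyl]-3,4-dihydro-2H-chromene | CC(C)[Si](C(C)C)(C(C)C)Oc1cc(OCc3ccccc3)c2c(c1)O[C@H](c1cc(OCc3ccccc3)c(OCc3ccccc3)c(OCc3ccccc3)c1)[C@H](OCc1ccccc1)C2
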